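(Readings and results come from a simulation on assumed constants, and the scatter is random.)

Per hour, the epsilon run makes 44.1 mM h⁻¹ of L up to its opening reading and 4.85 mM h⁻¹ over its last interval, and two chemists dispute what this drop means for the zeta flask, which repeats the epsilon charge and runs to 15 h.

| flask | E | Z | time |
|---|---|---|---|
| epsilon | 250 mM | 300 mM |  |
| gamma | 130 mM | 180 mM |  |
| theta | 250 mM | 900 mM |  |
| eta | 750 mM | 300 mM |  |
| zeta | 250 mM | 300 mM | 15 h |

- epsilon run (time / h: [L] / mM): 0.27: 11.9; 0.81: 33.9; 1.5: 57.0; 2.5: 77.5; 3.5: 92.0; 4.7: 102.3; 6.0: 108.6
- gamma run (time / h: [L] / mM): 0.27: 6.0; 0.81: 16.9; 1.5: 25.7; 2.5: 34.7; 3.5: 43.4; 4.7: 48.2; 6.0: 50.1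
- theta run (time / h: [L] / mM): 0.27: 19.3; 0.81: 51.5; 1.5: 79.1; 2.5: 100.4; 3.5: 112.2; 4.7: 112.2; 6.0: 107.6
- eta run (time / h: [L] / mM): 0.27: 20.2; 0.81: 60.0; 1.5: 97.4; 2.5: 139.2; 3.5: 167.3; 4.7: 187.0; 6.0: 201.6

(each reading ± 1 mM)

- Overall: E + Z -> L.
- Constant volume, constant temperature.
- "The second partner" is Z.
- An order is taken over about fifteen percent of the charge, up and down.

- how the opening rate goes with [Z] round the charge of the epsilon run: the exponent of the rate at two percent of E gone to L
- how the opening rate goes with [E] round the charge of the epsilon run: the exponent of the rate at two percent of E gone to L (one fixed amount of L, the same in the runs compared)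
- L in the zeta run at 15 h, as a share of the E charged

The first chemist holds that the partners are simply being used up, with E the limiting reagent, so the opening rate, taken as a plain product of E and Z, carries the zeta flask to 76.9 % of its E.

The second answers from the epsilon tail, where the interval before the last gives 8.58 mM h⁻¹, a fall by 1.77, while the product of the E and Z remaining falls by 1.10. She therefore reads 2.19 h as the time in which the rate of making L shrinks by the factor e, the lifetime of the tail.

Counting lifetimes, 15 h is 6.85 of them, so on this reading the making of L has faded out by then, and the middle of the last epsilon interval plus the last rate times one lifetime gives an estimated level of 116 mM of L. I side with her and take off one thing more: the theta readings fall by a net 3.54 mM h⁻¹ at the end, and if that loss goes with L and Z, the Z left in the zeta flask costs about 7.69 mM, which leaves an estimated 43.3 %.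

For the orders, the opening readings rise by 1.62 on tripling Z and 1.70 on tripling E, exponents of 0.440 and 0.482 across a wide upward span, and I expect the local values at the epsilon charge to lie somewhat higher.

The forecast gives 0.55 for Z and 0.6 for E, and for the yield 42 %, a little below mine, reckoned from the remark that “The epsilon tail fades at about 0.45 per hour”.

The zeta flask gives 38.5 % of its E as L, or 96.2 mM, well under the first chemist's figure, which was set on the opening epsilon reading at 0.123 lifetimes and so is fit for times short against a lifetime, and the orders round the epsilon charge are 0.62 in Z and 0.75 in E.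

    E + Z ⇌ G, settled at all times (7.850 M⁻¹)
    E + Z → L (2.797 M⁻¹ h⁻¹)
    L + Z → J (0.2218 M⁻¹ h⁻¹)
    E → Ja (0.3398 h⁻¹)

The eta run has a rate of 84 mM h⁻¹ where two percent of the epsilon E have turned, and it reaches a quarter of its E charge at 4.69 h, which is 2.14 epsilon lifetimes. That rate and lifetime reckon 162 mM of L by then, while the eta flask holds 188 mM of L.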